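**Strategy**

Locants: C1 ketone carbon; C2=C3 enone alkene; C4 and C11 cyclobutane CH atoms on C3 and C1; C5 cyclobutane CH on C6 (CMe2); C7, C9 carbinols; C10 quaternary ring carbon. The route exploits the cyclobutane C4–C5–C11–C10, whose corners C5 and C10 are spanned by the chain C6–C9 (seven-membered ring). C10–C11 is taken from a keteniminium ion and C5=C4 from the near alkene of a diene, so one crossed [2+2] cycloaddition forms C5–C11 and C4–C10 and closes both rings. Its precursor is an open-chain pyrrolidine amide with a cis C8=C9 tether, the C7 silyl ether and an (E)-isoprenyl end; the enone bridge C1–C3 follows.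

Key step: step 9

**Remarks on the chemistry (assumptions)**
- C10 becomes trigonal in the keteniminium ion, so every open-chain compound containing C10 is carried as a mixture of epimers at that carbon (chain C2), and its SMILES leaves the centre open.
- The C7 oxygen carries a triisopropylsilyl group: it is not expected to migrate to the C5 alkoxide set free in the lactol olefination, it survives the acid of step 10, and its bulk screens one face of C8=C9 in step 13.
- The aldehyde of step 10 is expected together with its C11 epimer; the two interconvert through the enol (DBU, CH2Cl2, rt), only the epimer named can cyclise in step 11, and recovered epimer is re-equilibrated and resubmitted.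

**Route**

Step 1
Reactants: 1 (S)-pantolactone
Product: 2 (3S)-4,4-dimethyl-3-(triisopropylsilyloxy)oxolan-2-one
Conditions: i-Pr3SiOTf, 2,6-lutidine, CH2Cl2, 0 °C → rt
Reagents that add atoms: triisopropylsilyl trifluoromethanesulfonate, CC(C)[Si](OS(=O)(=O)C(F)(F)F)(C(C)C)C(C)C
Why: Silyl ether formation with a silyl triflate and a hindered pyridine base is the standard protection of a congested secondary alcohol, and the future C7 stereocentre is not touched.

Step 2
Reactants: 2 (3S)-4,4-dimethyl-3-(triisopropylsilyloxy)oxolan-2-one
Product: 3 (3S)-4,4-dimethyl-3-(triisopropylsilyloxy)oxolan-2-ol (lactol; both anomers)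
Conditions: i-Bu2AlH, CH2Cl2, −78 °C; aq. KNaC4H4O6
Reagents that add atoms: none
Why: Low-temperature i-Bu2AlH reduction of a lactone stops at the lactol because the aluminium hemiacetal collapses only on work-up (partial lactone reduction), and C7 is unaffected.

Step 3
Reactants: 4 methacrylic acid
Product: 5 (2-carboxypropyl)triphenylphosphonium bromide (racemic)
Conditions: Ph3P·HBr, MeCN, reflux
Reagents that add atoms: triphenylphosphine hydrobromide, [Br-].c1ccc(cc1)[PH+](c1ccccc1)c1ccccc1
Why: Conjugate (phospha-Michael) addition of the phosphine to the protonated acrylic acid gives the β-carboxyalkyl phosphonium salt; the new centre C10 is racemic, which has no consequence.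

Step 4
Reactants: 3 (3S)-4,4-dimethyl-3-(triisopropylsilyloxy)oxolan-2-ol; 5 (2-carboxypropyl)triphenylphosphonium bromide
Product: 7 (3Z,5R)-7-hydroxy-2,6,6-trimethyl-5-(triisopropylsilyloxy)hept-3-enoic acid, via carboxylate ylide 6 (not isolated)
Conditions: NaN(SiMe3)2, THF, 0 °C; then 3, −78 °C → rt; aq. citric acid
Reagents that add atoms: none
Why: Wittig olefination of the lactol through its open hydroxy-aldehyde form with a non-stabilised ylide under lithium-free conditions should give the (Z)-C8=C9 alkene via the kinetically preferred cis-oxaphosphetane, the carboxylate keeping C10–H inert so that the alkene stays out of conjugation, and C7 is retained because olefination outruns enolisation of the α-silyloxy aldehyde.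

Step 5
Reactants: 7 (3Z,5R)-7-hydroxy-2,6,6-trimethyl-5-(triisopropylsilyloxy)hept-3-enoic acid
Product: 8 (3Z,5R)-2,6,6-trimethyl-7-oxo-5-(triisopropylsilyloxy)hept-3-enoic acid
Conditions: Dess–Martin periodinane, CH2Cl2, 0 °C → rt
Reagents that add atoms: none
Why: Dess–Martin oxidation converts the neopentyl primary alcohol into the aldehyde, which can neither enolise nor eliminate because C6 is quaternary.

Step 6
Reactants: 9 methallyl chloride
Product: 10 tributyl(2-methylprop-2-en-1-yl)phosphonium chloride
Conditions: PBu3, MeCN, 60 °C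
Reagents that add atoms: tributylphosphine, CCCCP(CCCC)CCCC
Why: SN2 quaternisation of the allylic chloride by the nucleophilic trialkylphosphine (phosphonium salt formation).

Step 7
Reactants: 8 (3Z,5R)-2,6,6-trimethyl-7-oxo-5-(triisopropylsilyloxy)hept-3-enoic acid; 10 tributyl(2-methylprop-2-en-1-yl)phosphonium chloride
Product: 12 (3Z,5R,7E)-2,6,6,9-tetramethyl-5-(triisopropylsilyloxy)deca-3,7,9-trienoic acid, via allylic ylide 11 (not isolated)
Conditions: KOtBu, THF, −78 °C; then 8, −78 °C → rt; aq. citric acid
Reagents that add atoms: none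
Why: Wittig reaction of an allylic trialkylphosphonium ylide, a class that favours the trans-oxaphosphetane and hence the (E)-diene, with a non-enolisable aldehyde, the carboxylate again keeping C10–H inert to the basic ylide.

Step 8
Reactants: 12 (3Z,5R,7E)-2,6,6,9-tetramethyl-5-(triisopropylsilyloxy)deca-3,7,9-trienoic acid; 13 pyrrolidine
Product: 15 (3Z,5R,7E)-2,6,6,9-tetramethyl-1-(pyrrolidin-1-yl)-5-(triisopropylsilyloxy)deca-3,7,9-trien-1-one, via benzotriazolyl ester 14 (not isolated)
Conditions: EDC·HCl, HOBt, CH2Cl2, 0 °C → rt
Reagents that add atoms: none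
Why: Carbodiimide-mediated amide coupling through the benzotriazolyl ester, run without added tertiary amine so that the β,γ-alkene does not shift into conjugation; C10 stays a mixture, which is irrelevant.

Step 9
Reactants: 15 (3Z,5R,7E)-2,6,6,9-tetramethyl-1-(pyrrolidin-1-yl)-5-(triisopropylsilyloxy)deca-3,7,9-trien-1-one
Product: 19 (1R,4R,6R,8R)-1,5,5-trimethyl-8-(prop-1-en-2-yl)-4-(triisopropylsilyloxy)bicyclo[4.1.1]oct-2-en-7-one, via O-triflyliminium triflate 16 (not isolated), via keteniminium triflate 17 (not isolated), via cyclobutaniminium triflate 18 (not isolated)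
Conditions: Tf2O, 2,4,6-collidine, ClCH2CH2Cl (0.01 M), 0 °C → 80 °C; then H2O, 50 °C
Reagents that add atoms: water, O
Why: O-Triflation of the amide and loss of the doubly activated C10–H give the alkenyl keteniminium ion 17; the near diene terminus C5 attacks the electrophilic central carbon C11, the charge passes to the allyl unit C4–C3–CH2, and the enamine carbon C10 closes onto C4, which is the bridged (crossed) mode of the intramolecular keteniminium–olefin [2+2] cycloaddition, established for three-atom tethers that give bicyclo[3.1.1]heptanones and extended here by one tether atom. The seven-membered ring closes first, by attack of C5 on C11 (7-exo with respect to C5=C4, both keteniminium carbons inside the ring), and the four-membered ring second, by 4-exo collapse of C10 onto the allyl cation at C4. C4 and C5 keep the trans relation of the (E)-alkene because the alkene adds suprafacially, and C10 has no freedom because the chain C6–C9 can span C5 and C10 on one face only, which puts the C10 methyl group on the other face. The absolute sense is relayed from C7: allylic 1,3-strain across the cis C8=C9 bond holds C7–H near the plane of the alkenyl keteniminium unit, and the fold that turns the large silyloxy group away from the pyrrolidinium-bearing C11, toward the small C4–H side, is expected to be favoured. The step needs the crossed regiochemistry (secured by allyl stabilisation of charge at C4, whereas the fused mode would put charge on the neopentyl C5), reaction at the near alkene (a seven- against a ten-membered ring, helped by the gem-dimethyl group and the cis-alkene), closure at C4 and not at the far allyl terminus, and facial selectivity (C7). High dilution suppresses intermolecular reaction, and water then hydrolyses iminium ion 18 to the ketone.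

Step 10
Reactants: 19 (1R,4R,6R,8R)-1,5,5-trimethyl-8-(prop-1-en-2-yl)-4-(triisopropylsilyloxy)bicyclo[4.1.1]oct-2-en-7-one
Product: 22 1,5,5-trimethyl-8-(prop-1-en-2-yl)-4-(triisopropylsilyloxy)bicyclo[4.1.1]oct-2-ene-7-carbaldehyde (formyl on C11 cis to isopropenyl on C4), via methoxymethylidene ylide 20 (not isolated), via enol ether 21 (not isolated)
Conditions: MeOCH2PPh3Cl, KN(SiMe3)2, THF, 0 °C → rt; then 2 M HCl, THF, rt
Reagents that add atoms: (methoxymethyl)triphenylphosphonium chloride, COC[P+](c1ccccc1)(c1ccccc1)c1ccccc1.[Cl-]; water, O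
Why: Wittig methoxymethylenation of the strained, non-enolisable cyclobutanone and acid hydrolysis of the enol ether add C1 as an aldehyde (one-carbon homologation); C11 is set on C-protonation, both epimers are expected and interconvert through the enol, and the epimer with the formyl group cis to the isopropenyl group is carried on.

Step 11
Reactants: 22 1,5,5-trimethyl-8-(prop-1-en-2-yl)-4-(triisopropylsilyloxy)bicyclo[4.1.1]oct-2-ene-7-carbaldehyde
Product: 23 tricyclic homoallylic alcohol (C1 carbinol; C3 methylidene; C8=C9; C7 OTIPS)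
Conditions: Me2AlCl, CH2Cl2, −78 °C → 0 °C
Reagents that add atoms: none
Why: Type-two intramolecular carbonyl-ene reaction in which the isopropenyl CH2 terminus (C2) attacks the Me2AlCl-activated aldehyde while a methyl hydrogen passes to oxygen, closing the six-membered ring C1–C2–C3–C4–C10–C11; only the cis epimer can reach, the methylaluminium reagent scavenges protons so that the cyclobutane next to the electron-poor C3 should not rearrange (as in ene reactions of pinene-type alkenes), and the new carbinol centre C1 is removed in step 12.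

Step 12
Reactants: 23 tricyclic homoallylic alcohol
Product: 25 tricyclic enone (C1 ketone; C2=C3 with 3-methyl; C8=C9; C7 OTIPS), via β,γ-unsaturated ketone 24 (not isolated)
Conditions: Dess–Martin periodinane, CH2Cl2, 0 °C → rt; then DBU (excess), rt
Reagents that add atoms: none
Why: Dess–Martin oxidation gives the β,γ-unsaturated ketone and DBU moves the exocyclic alkene into conjugation through the dienolate (base-mediated alkene isomerisation), the endocyclic trisubstituted enone being the thermodynamic product and C4 and C11 being bridgeheads that cannot enolise.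

Step 13
Reactants: 25 tricyclic enone
Product: 26 8,9-epoxide of 25 (epoxide oxygen trans to the C7 oxygen)
Conditions: mCPBA, CH2Cl2, 0 °C → rt
Reagents that add atoms: 3-chloroperoxybenzoic acid, OOC(=O)c1cccc(Cl)c1
Why: Peracid (Prilezhaev) epoxidation of the only electron-rich alkene; the bulky allylic silyloxy group on C7 screens its own face, so oxygen should arrive on the face turned toward C11, which sets the C9 configuration.

Step 14
Reactants: 26 8,9-epoxide of 25
Product: 27 epoxy alcohol (free C7 hydroxyl trans to the epoxide)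
Conditions: Bu4NF, THF, 0 °C → 40 °C
Reagents that add atoms: none
Why: Fluoride-induced cleavage of the silyl ether (desilylation) frees the C7 hydroxyl needed to direct the next step, while epoxide and enone do not react with fluoride under these conditions.

Step 15
Reactants: 27 epoxy alcohol
Product: 28 triol (C1 allylic alcohol as either epimer; anti-7,9-diol)
Conditions: NaAlH2(OCH2CH2OMe)2, THF, 0 °C → rt; aq. KNaC4H4O6
Reagents that add atoms: none
Why: Reductive opening of a 2,3-epoxy alcohol by an alkoxyaluminium hydride, in which the C7 aluminate, lying trans to the epoxide oxygen, delivers hydride to C8 from the rear of the C8–O bond while the neopentyl C9 is shielded, so that the C9–O bond and the configurations at C7 and C9 are kept and the anti-1,3-diol results; the enone carbonyl is reduced in the 1,2-sense at the same time, which step 16 reverses.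

Step 16
Reactants: 28 triol
Product: 29 enone diol (7R,9R)
Conditions: MnO2, CH2Cl2, rt
Reagents that add atoms: none
Why: MnO2 oxidises allylic alcohols selectively, so the C1 carbinol returns to the enone while the two saturated secondary hydroxyls remain.

Step 17
Reactants: 29 enone diol
Product: 30 target bis(3-methylbutanoate)
Conditions: 3-methylbutanoyl chloride, pyridine, DMAP, CH2Cl2, 0 → 40 °C
Reagents that add atoms: 3-methylbutanoyl chloride, CC(C)CC(Cl)=O
Why: DMAP-catalysed acylation with excess acid chloride esterifies both hindered secondary alcohols without touching any stereocentre.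

**Compound list**

1 | (S)-pantolactone, (3S)-3-hydroxy-4,4-dimethyloxolan-2-one | CC1(C)COC(=O)[C@H]1O | starting material
2 | (3S)-4,4-dimethyl-3-(triisopropylsilyloxy)oxolan-2-one | CC1(C)COC(=O)[C@H]1O[Si](C(C)C)(C(C)C)C(C)C | intermediate
3 | (3S)-4,4-dimethyl-3-(triisopropylsilyloxy)oxolan-2-ol (lactol, both anomers) | CC1(C)COC(O)[C@H]1O[Si](C(C)C)(C(C)C)C(C)C | intermediate
4 | methacrylic acid (2-methylprop-2-enoic acid) | CC(=C)C(=O)O | starting material
5 | (2-carboxypropyl)triphenylphosphonium bromide (racemic) | CC(C[P+](c1ccccc1)(c1ccccc1)c1ccccc1)C(=O)O.[Br-] | intermediate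
6 | sodium 2-methyl-3-(triphenylphosphoranylidene)propanoate (carboxylate ylide) | CC(C=P(c1ccccc1)(c1ccccc1)c1ccccc1)C(=O)[O-].[Na+] | intermediate (not isolated)
7 | (3Z,5R)-7-hydroxy-2,6,6-trimethyl-5-(triisopropylsilyloxy)hept-3-enoic acid (both C2 epimers) | OC(=O)C(C)/C=C\[C@@H](O[Si](C(C)C)(C(C)C)C(C)C)C(C)(C)CO | intermediate
8 | (3Z,5R)-2,6,6-trimethyl-7-oxo-5-(triisopropylsilyloxy)hept-3-enoic acid (both C2 epimers) | OC(=O)C(C)/C=C\[C@@H](O[Si](C(C)C)(C(C)C)C(C)C)C(C)(C)C=O | intermediate
9 | methallyl chloride (3-chloro-2-methylprop-1-ene) | CC(=C)CCl | starting material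
10 | tributyl(2-methylprop-2-en-1-yl)phosphonium chloride | CC(=C)C[P+](CCCC)(CCCC)CCCC.[Cl-] | intermediate
11 | tributyl(2-methylprop-2-en-1-ylidene)phosphorane (allylic ylide) | CC(=C)C=P(CCCC)(CCCC)CCCC | intermediate (not isolated)
12 | (3Z,5R,7E)-2,6,6,9-tetramethyl-5-(triisopropylsilyloxy)deca-3,7,9-trienoic acid (both C2 epimers) | OC(=O)C(C)/C=C\[C@@H](O[Si](C(C)C)(C(C)C)C(C)C)C(C)(C)/C=C/C(C)=C | intermediate
13 | pyrrolidine | C1CCNC1 | starting material
14 | benzotriazol-1-yl ester of acid 12 | O=C(On1nnc2ccccc12)C(C)/C=C\[C@@H](O[Si](C(C)C)(C(C)C)C(C)C)C(C)(C)/C=C/C(C)=C | intermediate (not isolated)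
15 | (3Z,5R,7E)-2,6,6,9-tetramethyl-1-(pyrrolidin-1-yl)-5-(triisopropylsilyloxy)deca-3,7,9-trien-1-one (both C2 epimers; precursor of the key step) | O=C(N1CCCC1)C(C)/C=C\[C@@H](O[Si](C(C)C)(C(C)C)C(C)C)C(C)(C)/C=C/C(C)=C | intermediate
16 | O-triflyliminium triflate of amide 15 | FC(F)(F)S(=O)(=O)OC(=[N+]1CCCC1)C(C)/C=C\[C@@H](O[Si](C(C)C)(C(C)C)C(C)C)C(C)(C)/C=C/C(C)=C.[O-]S(=O)(=O)C(F)(F)F | intermediate (not isolated)
17 | keteniminium triflate, 1-[(3Z,5R,7E)-2,6,6,9-tetramethyl-5-(triisopropylsilyloxy)deca-1,3,7,9-tetraen-1-ylidene]pyrrolidinium trifluoromethanesulfonate | C(=[N+]1CCCC1)=C(C)/C=C\[C@@H](O[Si](C(C)C)(C(C)C)C(C)C)C(C)(C)/C=C/C(C)=C.[O-]S(=O)(=O)C(F)(F)F | intermediate (not isolated)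
18 | cyclobutaniminium triflate (pyrrolidinium ylidene on C11 of the bicyclo[4.1.1]octene; ring centres as in 19) | C=C(C)[C@H]1[C@H]2C(=[N+]3CCCC3)[C@]1(C)C=C[C@@H](O[Si](C(C)C)(C(C)C)C(C)C)C2(C)C.[O-]S(=O)(=O)C(F)(F)F | intermediate (not isolated)
19 | (1R,4R,6R,8R)-1,5,5-trimethyl-8-(prop-1-en-2-yl)-4-(triisopropylsilyloxy)bicyclo[4.1.1]oct-2-en-7-one (isopropenyl on C4 trans to C6 on C5; product of the key step) | C=C(C)[C@H]1[C@H]2C(=O)[C@]1(C)C=C[C@@H](O[Si](C(C)C)(C(C)C)C(C)C)C2(C)C | intermediate
20 | (methoxymethylidene)triphenylphosphorane | COC=P(c1ccccc1)(c1ccccc1)c1ccccc1 | intermediate (not isolated)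
21 | 7-(methoxymethylidene) enol ether of 19 (both alkene isomers) | C=C(C)[C@H]1[C@H]2C(=COC)[C@]1(C)C=C[C@@H](O[Si](C(C)C)(C(C)C)C(C)C)C2(C)C | intermediate (not isolated)
22 | 1,5,5-trimethyl-8-(prop-1-en-2-yl)-4-(triisopropylsilyloxy)bicyclo[4.1.1]oct-2-ene-7-carbaldehyde, formyl on C11 cis to isopropenyl on C4 (both on the cyclobutane face away from the C6–C9 bridge); other centres as in 19 | C=C(C)[C@H]1[C@H]2[C@@H](C=O)[C@]1(C)C=C[C@@H](O[Si](C(C)C)(C(C)C)C(C)C)C2(C)C | intermediate
23 | tricyclic homoallylic alcohol: C1 carbinol (either epimer), methylidene on C3, C8=C9, OTIPS on C7; C4, C5, C7, C10, C11 as in 30 | C=C1CC(O)[C@@H]2[C@@H]3[C@H]1[C@@]2(C)C=C[C@@H](O[Si](C(C)C)(C(C)C)C(C)C)C3(C)C | intermediate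
24 | tricyclic β,γ-unsaturated ketone: C1 ketone, methylidene on C3; otherwise as 23 | C=C1CC(=O)[C@@H]2[C@@H]3[C@H]1[C@@]2(C)C=C[C@@H](O[Si](C(C)C)(C(C)C)C(C)C)C3(C)C | intermediate (not isolated)
25 | tricyclic enone: C1 ketone, C2=C3 (3-methyl), C8=C9, OTIPS on C7; ring centres as in 30 | CC1=CC(=O)[C@@H]2[C@@H]3[C@H]1[C@@]2(C)C=C[C@@H](O[Si](C(C)C)(C(C)C)C(C)C)C3(C)C | intermediate
26 | 8,9-epoxide of 25, epoxide oxygen on the face toward C11 and trans to the C7 oxygen | CC1=CC(=O)[C@@H]2[C@@H]3[C@H]1[C@@]2(C)[C@@H]4O[C@@H]4[C@@H](O[Si](C(C)C)(C(C)C)C(C)C)C3(C)C | intermediate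
27 | epoxy alcohol: 26 with free C7 hydroxyl | CC1=CC(=O)[C@@H]2[C@@H]3[C@H]1[C@@]2(C)[C@@H]4O[C@@H]4[C@@H](O)C3(C)C | intermediate
28 | triol: C1 allylic alcohol (either epimer), (7R,9R)-diol, C2=C3; ring centres as in 30 | CC1=CC(O)[C@@H]2[C@@H]3[C@H]1[C@@]2(C)[C@H](O)C[C@@H](O)C3(C)C | intermediate
29 | enone diol, (4R,5S,7R,9R,10R,11R)-7,9-dihydroxy-3,6,6,10-tetramethyl tricyclic enone (route locants) | CC1=CC(=O)[C@@H]2[C@@H]3[C@H]1[C@@]2(C)[C@H](O)C[C@@H](O)C3(C)C | intermediate
30 | (1R,2R,3R,5R,7S,8R)-2,6,6,11-tetramethyl-9-oxotricyclo[5.4.0.0^2,8]undec-10-ene-3,5-diyl bis(3-methylbutanoate); route locants (4R,5S,7R,9R,10R,11R) | CC1=CC(=O)[C@@H]2[C@@H]3[C@H]1[C@@]2(C)[C@H](OC(=O)CC(C)C)C[C@@H](OC(=O)CC(C)C)C3(C)C | target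

**Step count, longest sequence, risks**

Total step count: 17. Longest linear sequence: 15 steps (steps 1, 2, 4, 5 and 7–17).

Steps most likely to fail:

1. Step 9. The cationic intermediate may be diverted before the four-membered ring closes: closure of the allyl cation at its far terminus to a six-membered ring, proton loss to a polyene, oligomerisation, or too weak a facial bias from C7. The fallback replaces the keteniminium ion by the neutral ketene, which sets out from acid 12 and makes step 8 unnecessary. Acid 12 is converted with (COCl)2 and catalytic DMF in CH2Cl2 at 0 °C into (3Z,5R,7E)-2,6,6,9-tetramethyl-5-(triisopropylsilyloxy)deca-3,7,9-trienoyl chloride F1. This is added slowly to Et3N in refluxing toluene at high dilution; dehydrochlorination at the doubly activated C10–H should give the alkenylketene (3Z,5R,7E)-2,6,6,9-tetramethyl-5-(triisopropylsilyloxy)deca-1,3,7,9-tetraen-1-one F2. Its thermal intramolecular [2+2] cycloaddition in the same bridged sense should deliver ketone 19 directly, where the route is rejoined.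

2. Step 11. The cyclisation depends on the formyl group standing cis to the isopropenyl group and passes through an electron-poor C3 next to the cyclobutane; slow interconversion of the C11 epimers, or a 1,2-shift of a ring bond toward C3 (ring expansion) under Lewis-acid activation, would drain material. The fallback closes the ring by metathesis at C2=C3 and sets out from aldehyde 22. Addition of CH2=CHMgBr in THF at −78 °C should give the vinyl carbinol F3 (22 with CH(OH)CH=CH2 in place of CHO, either C1 epimer). Ring-closing metathesis between its vinyl and isopropenyl groups with the second-generation Grubbs catalyst RuCl2(=CHPh)(PCy3)(H2IMes) in CH2Cl2 at 40 °C should give the tricyclic allylic alcohol F4 (25 with C1–OH in place of C1=O). Dess–Martin oxidation of F4 leads to enone 25, where the route is rejoined; steps 11 and 12 are replaced, and C2 then stems from the Grignard reagent.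

3. Step 15. Hydride may add to the enone in the conjugate sense, or may open the congested epoxide slowly or at the wrong carbon. The fallback uses a selenium nucleophile and a radical reduction, which leave the enone untouched, and sets out from epoxy alcohol 27. PhSeNa (made beforehand from PhSeSePh and NaBH4 in EtOH so that no free borohydride remains) should open the epoxide by SN2 attack at the less hindered C8, giving the 8-(phenylselanyl) anti-7,9-diol F5 (29 with SePh on C8 trans to the C9 hydroxyl). Bu3SnH and AIBN in toluene at 80 °C then replace selenium by hydrogen and give enone diol 29, where the route is rejoined; steps 15 and 16 are replaced.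

**Further compounds**

F1 | step 9 | (3Z,5R,7E)-2,6,6,9-tetramethyl-5-(triisopropylsilyloxy)deca-3,7,9-trienoyl chloride (both C2 epimers) | ClC(=O)C(C)/C=C\[C@@H](O[Si](C(C)C)(C(C)C)C(C)C)C(C)(C)/C=C/C(C)=C
F2 | step 9 | (3Z,5R,7E)-2,6,6,9-tetramethyl-5-(triisopropylsilyloxy)deca-1,3,7,9-tetraen-1-one (alkenylketene) | O=C=C(C)/C=C\[C@@H](O[Si](C(C)C)(C(C)C)C(C)C)C(C)(C)/C=C/C(C)=C
F3 | step 11 | vinyl carbinol: 22 with CH(OH)CH=CH2 in place of CHO (either C1 epimer) | C=C(C)[C@H]1[C@H]2[C@@H](C(O)C=C)[C@]1(C)C=C[C@@H](O[Si](C(C)C)(C(C)C)C(C)C)C2(C)C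
F4 | step 11 | tricyclic allylic alcohol: 25 with C1–OH in place of C1=O (either C1 epimer) | CC1=CC(O)[C@@H]2[C@@H]3[C@H]1[C@@]2(C)C=C[C@@H](O[Si](C(C)C)(C(C)C)C(C)C)C3(C)C
F5 | step 15 | 8-(phenylselanyl) anti-7,9-diol: 29 with SePh on C8 trans to the C9 hydroxyl | CC1=CC(=O)[C@@H]2[C@@H]3[C@H]1[C@@]2(C)[C@H](O)[C@@H]([Se]c4ccccc4)[C@@H](O)C3(C)C
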